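The numbers in the tables were generated by integration for an exercise, and the scatter is random.

The easy step was a subtraction. I counted one equivalent of coupling partner as going into the starting material, the limiting reagent, so by that count the maple flask had 0.600 equiv to spare and the alder flask 1.80 equiv.

| setting | maple | alder | amber | red | ochre |
|---|---|---|---|---|---|
| starting material | 0.20 M | 0.20 M | 0.20 M | 0.20 M | 0.20 M |
| coupling partner | 1.6 equiv | 2.8 equiv | 2.50 equiv | 3.00 equiv | 4.00 equiv |
| remark | run made earlier | run made earlier |  |  |  |
| time |  |  | 20 h | 20 h | 20 h |

| run | time / h | single product / % |
|---|---|---|
| maple | 1.00 | 84.1 |
| maple | 2.00 | 87.6 |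
| maple | 4.00 | 87.2 |
| maple | 8.00 | 88.4 |
| maple | 15.0 | 88.5 |
| alder | 1.33 | 86.8 |
| alder | 4.00 | 82.7 |
| alder | 6.00 | 80.6 |
| alder | 10.0 | 79.8 |
| alder | 15.0 | 79.0 |

(each reading ± 0.5 percentage points)

1. how much single product is there at the end, in percent of the starting material charged: for each flask in turn (amber, red, ochre)



Time was the first setting I turned. By hand, a longer wait should cost single product for as long as spare partner stands beside it, and in the alder run it did. The alder reading fell 4.1 percentage points from 1.33 h to 4.00 h, a factor of 3.01 in time, and 3.7 points from there to 15.0 h, a factor of 3.75. Like falls for like factors of time suggested a loss running with the logarithm of time. So I supposed that the partner destroys itself at the square of its own concentration and falls as one over time, with single product lost at a rate first order in that partner. Between 10.0 h and 15.0 h the alder reading moved 0.8 points, against a scatter of 0.5 points, and I chose to take the last readings as endings.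

Equivalents were the second setting. By hand, a larger charge of such a partner dies faster, so each factor of spare partner should cost a like fraction of single product, which is a power law. The logarithm of the ratio of the last maple reading to the last alder reading, over that of the two spares, gave 0.103. This reading is the excess order, the power of the spare partner to which the ending single product is inversely proportional at the starting concentration these flasks share. From the alder ending I reckoned 80.5% for amber, 78.1% for red and 74.9% for ochre.

The forecast, which held that “Excess partner therefore consumes product, but the loss stops”, gave 82.5%, 76.5% and 64%. For ochre my figure stood higher than the forecast's.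

The flasks gave 80.4%, 77.4% and 73.4% at 20 h.

    starting material + coupling partner → single product (k = 28.7 M⁻¹ h⁻¹)
    coupling partner + single product → over-reaction product (k = 0.0669 M⁻¹ h⁻¹)
    2 coupling partner → self-condensation product (k = 5.18 M⁻¹ h⁻¹)
    coupling partner + single product → double product (k = 0.986 M⁻¹ h⁻¹)

In the ochre flask, coupling partner stood at 0.079% of its own charge at 20.0 h. Starting from the red ending, the excess order reckons 74.2% for ochre, and the ochre flask gave 73.4%.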